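**Assumption:** onind and the acylfilicinic intermediates are drawn as single enol tautomers; each SMILES stands for the rapidly equilibrating tautomer set.

**Retrosynthetic overview**
1. Onind is a central isobutyrylphloroglucinol ring joined through two CH2 bridges to two identical 3'-isobutyryl-5',5'-dimethylcyclohexanetrione rings; the last step is global O-demethylation of penta-O-methyl onind 15.
2. Feature used: in each outer ring the carbons C6' (ring C=O next to CMe2), C1' (bridge carbon), C2' (C–O), C3' and the isobutyryl carbonyl carbon are the C2–C6 chain of a 4-methoxy-6-isopropyl-2-pyrone, and the remaining C4'–C5'(Me2) pair is an isobutyrate unit.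
3. Key disconnection: both outer carbocycles are cut at C5'–C6' and C3'–C4', back to bis-pyrone 11 and two methyl isobutyrate enolates (acyl addition, pyrone opening, Dieckmann reclosure).
4. Bis-pyrone 11 comes from C3-benzylation of 4-hydroxy-6-isopropyl-2-pyrone 9 (from dioxinone 5 and isobutyryl chloride through an acylketene) with bis(chloromethyl) ketone 4 (from 1,3,5-trimethoxybenzene by acylation and double chloromethylation), then O-methylation.
5. Ring order: the aromatic ring is bought, the two pyrone rings are made in step 4, and both outer carbocycles close together in step 7.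

Key step: step 7

**Step 1**
Reactants: 1 1,3,5-trimethoxybenzene; 2 isobutyryl chloride
Product: 3 2-methyl-1-(2,4,6-trimethoxyphenyl)propan-1-one
Conditions: AlCl3 (1.1 equiv), CH2Cl2, −10 to 0 °C, short reaction time; ice/dilute HCl work-up
Reagents that add atoms: none
Why: Friedel–Crafts acylation of a strongly activated arene, in which the first acyl group deactivates the ring enough to stop at monoacylation and the low temperature limits AlCl3-induced loss of an ortho methyl ether.

**Step 2**
Reactants: 3 2-methyl-1-(2,4,6-trimethoxyphenyl)propan-1-one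
Product: 4 1-[3,5-bis(chloromethyl)-2,4,6-trimethoxyphenyl]-2-methylpropan-1-one
Conditions: (CH2O)n (5 equiv), HCl (g) to saturation, AcOH, 45 °C
Reagents that add atoms: formaldehyde (from paraformaldehyde), C=O; hydrogen chloride, Cl
Why: Blanc chloromethylation at the only two free ring positions, each ortho/para to three methoxy groups, with excess formaldehyde and saturating HCl to trap each benzylic cation as the chloride before it can alkylate another arene; the fully substituted product can no longer form diarylmethanes.

**Step 3**
Reactants: 5 2,2,6-trimethyl-4H-1,3-dioxin-4-one (2 equiv); 2 isobutyryl chloride (1 equiv)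
Product: 7 2,2-dimethyl-6-(3-methyl-2-oxobutyl)-4H-1,3-dioxin-4-one, via lithium dioxinone dienolate 6 (not isolated)
Conditions: LiN(SiMe3)2 (2.1 equiv), THF, −78 °C; then 2, −78 to −20 °C; aq. NH4Cl
Reagents that add atoms: none
Why: γ-selective C-acylation of the vinylogous ester dienolate by the acid chloride (Claisen-type acylation), with the second equivalent of dienolate taking up the acidic proton of the keto-dioxinone so that it is not acylated again.

**Step 4**
Reactants: 7 2,2-dimethyl-6-(3-methyl-2-oxobutyl)-4H-1,3-dioxin-4-one
Product: 9 4-hydroxy-6-isopropyl-2H-pyran-2-one, via acylketene 8 (not isolated)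
Conditions: toluene, 110 °C
Reagents that add atoms: none
Why: thermal retro-[4+2] loss of acetone gives the acylketene, which is captured by the enol oxygen of the δ-ketone (intramolecular O-acylation) to close the 2-pyrone ring, the standard dioxinone route to 6-alkyl-4-hydroxy-2-pyrones.

**Step 5**
Reactants: 4 1-[3,5-bis(chloromethyl)-2,4,6-trimethoxyphenyl]-2-methylpropan-1-one; 9 4-hydroxy-6-isopropyl-2H-pyran-2-one (2.4 equiv)
Product: 10 1-[3,5-bis[(4-hydroxy-6-isopropyl-2-oxo-2H-pyran-3-yl)methyl]-2,4,6-trimethoxyphenyl]-2-methylpropan-1-one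
Conditions: (CF3)2CHOH, 50 °C
Reagents that add atoms: none
Why: Friedel–Crafts-type SN1 benzylation, in which the ionizing solvent turns each trialkoxybenzylic chloride into a stabilized cation that the hydroxypyrone captures at C3, its most nucleophilic carbon, while any O-benzyl ether re-ionizes under the acidic conditions and funnels to the C-alkylated product.

**Step 6**
Reactants: 10 1-[3,5-bis[(4-hydroxy-6-isopropyl-2-oxo-2H-pyran-3-yl)methyl]-2,4,6-trimethoxyphenyl]-2-methylpropan-1-one
Product: 11 1-[3,5-bis[(6-isopropyl-4-methoxy-2-oxo-2H-pyran-3-yl)methyl]-2,4,6-trimethoxyphenyl]-2-methylpropan-1-one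
Conditions: Me2SO4 (3 equiv), K2CO3, acetone, reflux
Reagents that add atoms: dimethyl sulfate, COS(=O)(=O)OC
Why: O-methylation of the vinylogous acid with a hard methylating agent and carbonate, the usual way to 4-methoxy-2-pyrones, under which the hindered aryl ketone and the benzylic CH2 groups are not deprotonated.

**Step 7**
Reactants: 11 1-[3,5-bis[(6-isopropyl-4-methoxy-2-oxo-2H-pyran-3-yl)methyl]-2,4,6-trimethoxyphenyl]-2-methylpropan-1-one; 12 methyl isobutyrate (6 equiv)
Product: 15 penta-O-methyl onind (2,4,6-trimethoxyphenyl isopropyl ketone whose 3- and 5-CH2 groups each carry a 3-isobutyryl-4-hydroxy-2-methoxy-5,5-dimethyl-6-oxocyclohexa-1,3-dien-1-yl ring), via lithium enolate of methyl isobutyrate 13 (not isolated), via ring-opened bis(dienolate) keto ester 14 (not isolated)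
Conditions: 12, LiN(i-Pr)2 (6 equiv), THF, −78 °C; then 11, −78 to 0 °C; cold 1 M HCl quench
Reagents that add atoms: none
Why: Proposed new method: the tertiary lithium ester enolate 13 should add 1,2 to each lactone carbonyl (pyrone C2, new C5'–C6' bond), and collapse of the tetrahedral alkoxide expels the ring oxygen as the C6 enolate, which turns the isopropyl-bearing carbon into the exocyclic isobutyryl ketone and leaves dienolate 14 with its nucleophilic carbon (old pyrone C5, C3' of the target) held cis to the new ketone across the former C3=C4 bond. That carbon then attacks the methyl ester in a Dieckmann condensation (new C3'–C4' bond), a 6-(enolexo)-exo-trig closure for each of the two outer rings, and loss of methoxide followed by deprotonation to the stabilized triketone enolate should pull both closures to completion. The closest known reaction types are the carbanion-induced ring transformation of 2-pyranones into benzenes and the base-mediated recyclization of a 4-methoxy-6-methyl-2-pyrone to a phloroglucinol ether; here the quaternary CMe2 carbon keeps the new ring non-aromatic. No stereocentre is formed. The step needs attack at the lactone carbonyl in preference to conjugate addition at C4 or C6, to proton abstraction and to addition at the aryl ketone, which the C4 methoxy donor, the isopropyl group on C6, the two ortho methoxy groups around the aryl ketone, the absence of any O–H and a hard lithium enolate at −78 °C should secure, with excess enolate covering any loss to enolization.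

**Step 8**
Reactants: 15 penta-O-methyl onind
Product: 16 onind
Conditions: BBr3 (15 equiv), CH2Cl2, −78 °C to rt; then H2O, 0 °C
Reagents that add atoms: none
Why: Lewis acid-mediated SN2 demethylation, in which the two vinylogous ester methyls and the two aryl methyls ortho to the ketone should cleave first through boron chelates and the central aryl ether, twisted out of conjugation by its two benzylic neighbours, follows at room temperature; hydrolysis of the borates releases the seven hydroxyls.

**Compound list**
1 | 1,3,5-trimethoxybenzene | COc1cc(OC)cc(OC)c1 | starting material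
2 | isobutyryl chloride | CC(C)C(=O)Cl | starting material
3 | 2-methyl-1-(2,4,6-trimethoxyphenyl)propan-1-one | CC(C)C(=O)c1c(OC)cc(OC)cc1OC | intermediate
4 | 1-[3,5-bis(chloromethyl)-2,4,6-trimethoxyphenyl]-2-methylpropan-1-one | CC(C)C(=O)c1c(OC)c(CCl)c(OC)c(CCl)c1OC | intermediate
5 | 2,2,6-trimethyl-4H-1,3-dioxin-4-one | CC1=CC(=O)OC(C)(C)O1 | starting material
6 | lithium dienolate of dioxinone 5 (6-methylene-2,2-dimethyl-1,3-dioxin-4-olate) | C=C1C=C([O-])OC(C)(C)O1.[Li+] | intermediate
7 | 2,2-dimethyl-6-(3-methyl-2-oxobutyl)-4H-1,3-dioxin-4-one | CC(C)C(=O)CC1=CC(=O)OC(C)(C)O1 | intermediate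
8 | acylketene 6-methyl-3,5-dioxohept-1-en-1-one | CC(C)C(=O)CC(=O)C=C=O | intermediate
9 | 4-hydroxy-6-isopropyl-2H-pyran-2-one | CC(C)C1=CC(O)=CC(=O)O1 | intermediate
10 | 1-[3,5-bis[(4-hydroxy-6-isopropyl-2-oxo-2H-pyran-3-yl)methyl]-2,4,6-trimethoxyphenyl]-2-methylpropan-1-one | CC(C)C(=O)c1c(OC)c(CC2=C(O)C=C(C(C)C)OC2=O)c(OC)c(CC2=C(O)C=C(C(C)C)OC2=O)c1OC | intermediate
11 | 1-[3,5-bis[(6-isopropyl-4-methoxy-2-oxo-2H-pyran-3-yl)methyl]-2,4,6-trimethoxyphenyl]-2-methylpropan-1-one | CC(C)C(=O)c1c(OC)c(CC2=C(OC)C=C(C(C)C)OC2=O)c(OC)c(CC2=C(OC)C=C(C(C)C)OC2=O)c1OC | intermediate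
12 | methyl isobutyrate | COC(=O)C(C)C | starting material
13 | lithium enolate of methyl isobutyrate | COC([O-])=C(C)C.[Li+] | intermediate
14 | dilithium bis(dienolate) of the doubly ring-opened keto ester; each arm is ArCH2–C[C(=O)CMe2CO2Me]=C(OMe)–CH=C(OLi)–iPr, with the acyl group cis to the CH=C(OLi) carbon and the enolate Z | CC(C)C(=O)c1c(OC)c(C/C(C(=O)C(C)(C)C(=O)OC)=C(\OC)/C=C(\[O-])C(C)C)c(OC)c(C/C(C(=O)C(C)(C)C(=O)OC)=C(\OC)/C=C(\[O-])C(C)C)c1OC.[Li+].[Li+] | intermediate
15 | penta-O-methyl onind | CC(C)C(=O)c1c(OC)c(CC2=C(OC)C(C(=O)C(C)C)=C(O)C(C)(C)C2=O)c(OC)c(CC2=C(OC)C(C(=O)C(C)C)=C(O)C(C)(C)C2=O)c1OC | intermediate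
16 | onind | CC(C)C(=O)C1=C(O)C(Cc2c(O)c(CC3=C(O)C(C)(C)C(=O)C(C(=O)C(C)C)=C3O)c(O)c(C(=O)C(C)C)c2O)=C(O)C(C)(C)C1=O | target

**Step count**
Total steps: 8. Longest linear sequence: 6 steps (1, 2, 5, 6, 7, 8 from compound 1, or 3, 4, 5, 6, 7, 8 from compound 5).

**Steps most likely to fail**

Step 7 (proposed new method). The ester enolate may act as a base at the vinylogous isopropyl methine of the pyrone, or add in conjugate fashion at C6, instead of adding to the lactone carbonyl. The opened keto ester may also fragment by retro-Claisen attack of methoxide before it closes. The fallback uses only known chemistry, sets out from compound 2 and returns at compound 16, leaving the methyl ether series. Phloroglucinol (Oc1cc(O)cc(O)c1) would be acylated with 2 (AlCl3, PhNO2/CH2Cl2) to phlorisobutyrophenone F1. Part of it would be C,C-dimethylated (MeI, NaOMe, MeOH) to isobutyrylfilicinic acid F2. Condensation of F1 with F2 (2.5 equiv) and aqueous formaldehyde (2.2 equiv) in dilute aqueous KOH at 0 °C, then acidification, should give onind 16 by the classical methylene-bridge coupling: the methylene-triketone formed from F2 and formaldehyde is trapped by the two free ring carbons of F1. The symmetric methylene-bis(filicinic acid) by-product would have to be separated.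

Step 8. The crowded central aryl ether may cleave incompletely. Prolonged exposure to the Lewis acid and to HBr during the quench may also cut or scramble the methylene bridges, or deacylate the triketone rings. The fallback moves the boron step to a sturdier intermediate and ends with a neutral hydrogenolysis; it sets out from compound 10 and returns at compound 16. BBr3 (CH2Cl2, −78 °C to rt) would cleave the three aryl methyl ethers of 10 to give the pentahydroxy bis-pyrone F3. Benzylation of all five hydroxyls (BnBr, K2CO3, DMF, 60 °C) would give the penta-O-benzyl bis-pyrone F4. The same pyrone-to-carbocycle swap with 12 and LiN(i-Pr)2 would give penta-O-benzyl onind F5. Hydrogenolysis (H2, Pd/C, EtOAc, rt) would then release 16.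

Step 5. The pyrone 4-hydroxyl may be benzylated in competition with C3, or the crowded benzylic chlorides may ionize too slowly and leave mono-alkylated material. The fallback replaces alkylation by a reductive Knoevenagel alkylation; it sets out from compound 4 and returns at compound 10. Oxidation of both chloromethyl groups with N-methylmorpholine N-oxide (MeCN, 40 °C) would give the dialdehyde F6. Condensation of F6 with 9 (2.2 equiv) in the presence of L-proline (cat.) and the Hantzsch ester (diethyl 2,6-dimethyl-1,4-dihydropyridine-3,5-dicarboxylate, 2.4 equiv) in CH2Cl2 at rt would form each 3-arylidene-pyran-2,4-dione and reduce it in situ, which fixes the new bond at pyrone C3 and gives 10.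

**Further compounds**
F1 | step 7 | phlorisobutyrophenone (2-methyl-1-(2,4,6-trihydroxyphenyl)propan-1-one) | CC(C)C(=O)c1c(O)cc(O)cc1O
F2 | step 7 | isobutyrylfilicinic acid (3,5-dihydroxy-2-isobutyryl-6,6-dimethylcyclohexa-2,4-dien-1-one) | CC(C)C(=O)C1=C(O)C=C(O)C(C)(C)C1=O
F3 | step 8 | 1-[2,4,6-trihydroxy-3,5-bis[(4-hydroxy-6-isopropyl-2-oxo-2H-pyran-3-yl)methyl]phenyl]-2-methylpropan-1-one | CC(C)C(=O)c1c(O)c(CC2=C(O)C=C(C(C)C)OC2=O)c(O)c(CC2=C(O)C=C(C(C)C)OC2=O)c1O
F4 | step 8 | penta-O-benzyl bis-pyrone (benzyl analogue of 11) | CC(C)C(=O)c1c(OCc2ccccc2)c(CC2=C(OCc3ccccc3)C=C(C(C)C)OC2=O)c(OCc2ccccc2)c(CC2=C(OCc3ccccc3)C=C(C(C)C)OC2=O)c1OCc1ccccc1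
F5 | step 8 | penta-O-benzyl onind (benzyl analogue of 15) | CC(C)C(=O)c1c(OCc2ccccc2)c(CC2=C(OCc3ccccc3)C(C(=O)C(C)C)=C(O)C(C)(C)C2=O)c(OCc2ccccc2)c(CC2=C(OCc3ccccc3)C(C(=O)C(C)C)=C(O)C(C)(C)C2=O)c1OCc1ccccc1
F6 | step 5 | 5-isobutyryl-2,4,6-trimethoxybenzene-1,3-dicarbaldehyde | CC(C)C(=O)c1c(OC)c(C=O)c(OC)c(C=O)c1OC
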